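Slowness is where I start: in this flask two substrates compete for the free catalyst and for the partner, much as two substrates compete for one enzyme.

    starting material + free catalyst ⇌ catalyst intermediate A (K1 = 92.4 M⁻¹, k1 = 44400 M⁻¹ min⁻¹)
    partner + catalyst intermediate A → free catalyst + target (k2 = 235 M⁻¹ min⁻¹)
    second substrate + free catalyst ⇌ catalyst intermediate B (K3 = 457 M⁻¹, k3 = 686 M⁻¹ min⁻¹)
    partner + catalyst intermediate B → free catalyst + second product (k4 = 1090 M⁻¹ min⁻¹)
    target + free catalyst ⇌ isomer of the product + free catalyst, rate k5*[free catalyst]*[target] forward; the back reaction follows from the equilibrium constant (K5 = 1.04, k5 = 6140 M⁻¹ min⁻¹)

starting material 10 mM; second substrate 2.00 equiv; partner 1.20 equiv; free catalyst 2.5 mol%; time 12 h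

- the state of affairs at 12 h: stopped, and by what, or still going (the partner has run out first / no working catalyst is left / it is still moving / forward and back rates have come level / all of the starting material has reacted)
- target at 12 h, in percent of the starting material charged
- isomer of the product at 12 h, in percent of the starting material charged

I turn the constants into times at the charged amounts. Catalyst intermediate A falls back to starting material in 0.00208 min but meets partner only every 0.355 min, so it falls back far sooner: it sits in rapid equilibrium. Catalyst intermediate B falls back in 0.666 min but meets partner every 0.0765 min, which is sooner, so a fraction 0.897 of what forms goes on to second product.

Dividing the flow into second product by the flow into target gives 4.72 at the charge. I call this ratio of the two flows the split. The partner is the limiting reagent, with 1.20 equiv against 3.00 equiv of the two substrates together, so the split shares it out.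

The split moves as partner falls. Once partner is nearly spent, catalyst intermediate B also returns to equilibrium. Second substrate is then near 0.800 equiv plus what the target side spared, and starting material stands a little under its charge. I take the two as level, which gives a late split of 22.9.

The target side's share of partner therefore falls from 0.175 to 0.0418. Their mean, applied to the partner charge, gives a conversion of 13.0% of the starting material.

Partner lasts roughly 6.73 min, far less than 12 h. So I expect partner to run out. Isomerisation takes 6.51 min with 10% of the catalyst free, also far less than the run, so the conversion divides by 1.04. I commit to 6.37% target and 6.62% isomer of the product.

The forecast says the partner has run out first, with 7% target (6.2% to 7.8%) and 7.2% isomer (6.4% to 8.1%). Its ground is that the “second substrate takes the partner about five times faster”. Its target figure stands higher than mine.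

The simulation gives the partner has run out first, with 7.07% target and 7.35% isomer of the product, inside the forecast's ranges and above my figure. Partner stands at 0%, and the largest change over the second half of the time is 0 percentage points. Second product over target plus isomer comes to 7.32, above the split at the charge and below the late split. In the neighbour flask with 0.500 equiv of second substrate, the split at the charge is 1.18 and second substrate ends at 0%. The same ratio there is 0.714, below that split, with 34.3% target and 35.7% isomer of the product.

All constants come from no measurement; the flask was simulated.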